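## Retrosynthetic overview

1. The last bond made is the prenyl C=C, by Wittig olefination of a γ-lactol. Until then the prenyl group and the C-1 hydroxyl are hidden together as the lactone ring of terebic acid.
2. C7=C8 is made by Wittig union of a C12 epoxy enal carrying that lactol (left) with a C35 polyenyl ylide (right end group joined to crocetin dialdehyde at C7'=C8').
3. The oxirane, the only ring of the target, is closed by O-atom transfer to the 3,4-olefin, as in the cell. It is done on a C12 dienenitrile in which C5=C6 is switched off by the nitrile and the prenyl olefin, which any electrophilic oxidant would attack first, does not yet exist. C-3 and C-4 are set by the reagent, matched with C-2.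
4. C-2 and C-2' have opposite sense, so the two antipodes of one racemic acid supply the two ends: (S)-terebic acid the left, (R)-terebic acid the right (lactol olefination, Mukaiyama hydration, vinyl carbinol to phosphonium salt).
5. Ring order: lactone (bought, temporary), then oxirane (step 6), then the lactol ring is opened in the last step. No carbocycle is made.

Assumptions: carotenoid numbering is used (C-1 to C-15 for the oxirane half, primed numbers for the other half); (±)-terebic acid and crocetin dialdehyde are bought; Oxone is written as its active salt KHSO5; steps 1 and 2 are the two collected fractions of one chromatographic separation and are counted as two steps because each delivers an isolated compound.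

## Route

Step 1
Reactants: 1 (±)-terebic acid
Product: 2 (S)-terebic acid
Conditions: preparative SFC on amylose tris(3,5-dimethylphenylcarbamate), CO2/MeOH (0.1% HCO2H), 35 °C; fraction of the (S)-acid collected
Reagents that add atoms: none
Why: Chromatographic resolution of enantiomers on a chiral stationary phase makes no bond and only sorts the antipodes; the (S)-acid carries the configuration needed at C-2 of the oxirane half.

Step 2
Reactants: 1 (±)-terebic acid
Product: 3 (R)-terebic acid
Conditions: same column and eluent as step 1 (preparative SFC, amylose tris(3,5-dimethylphenylcarbamate), CO2/MeOH with 0.1% HCO2H, 35 °C); fraction of the (R)-acid collected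
Reagents that add atoms: none
Why: The same chromatographic resolution of enantiomers delivers the antipode, which is not waste because C-2' of the target has the opposite sense to C-2; no bond is made and the configuration is fixed by the fraction taken.

Step 3
Reactants: 2 (S)-terebic acid
Product: 4 (4R)-4-(hydroxymethyl)-5,5-dimethyloxolan-2-one
Conditions: BH3·SMe2 (1.3 equiv), THF, 0 → 20 °C; MeOH quench, evaporation
Reagents that add atoms: none
Why: Borane reduction takes the carboxylic acid through its acyloxyborane much faster than the γ-lactone, and the stereocentre is untouched (the descriptor changes from S to R only because the substituent priorities change).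

Step 4
Reactants: 4 (4R)-4-(hydroxymethyl)-5,5-dimethyloxolan-2-one
Product: 5 (3S)-2,2-dimethyl-5-oxooxolane-3-carbaldehyde
Conditions: Dess–Martin periodinane, NaHCO3, CH2Cl2, 0 → 20 °C; used at once
Reagents that add atoms: none
Why: Dess–Martin oxidation of the primary alcohol under buffered, base-free conditions keeps the α-stereocentre and the β-acyloxy group in place, and working without delay forestalls translactonisation of 4.

Step 5
Reactants: 5 (3S)-2,2-dimethyl-5-oxooxolane-3-carbaldehyde
Product: 6 (2E,4E)-5-[(3R)-2,2-dimethyl-5-oxooxolan-3-yl]-3-methylpenta-2,4-dienenitrile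
Conditions: diethyl (3-cyano-2-methylallyl)phosphonate, LiN(SiMe3)2, THF, −78 → −20 °C; 2Z isomer removed on silica and re-equilibrated with I2 (cat.)
Reagents that add atoms: diethyl (3-cyano-2-methylallyl)phosphonate, CCOP(=O)(OCC)CC(C)=CC#N
Why: Horner–Wadsworth–Emmons olefination with the preformed lithium phosphonate adds to the aldehyde at −78 °C faster than it deprotonates it and gives the E C3=C4 bond, while the stereocentre (now R by the priority rules) is retained.

Step 6
Reactants: 6 (2E,4E)-5-[(3R)-2,2-dimethyl-5-oxooxolan-3-yl]-3-methylpenta-2,4-dienenitrile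
Product: 7 (2E)-3-{(2R,3R)-3-[(3R)-2,2-dimethyl-5-oxooxolan-3-yl]oxiran-2-yl}but-2-enenitrile
Conditions: 1,2:4,5-di-O-isopropylidene-β-D-erythro-2,3-hexodiulo-2,6-pyranose (0.3 equiv), KHSO5 (as 2KHSO5·KHSO4·K2SO4), K2CO3, Bu4NHSO4 (cat.), MeCN/dimethoxymethane/aq. Na2B4O7 (pH about 10), 0 °C
Reagents that add atoms: potassium peroxymonosulfate (Oxone), [K+].[O-]S(=O)(=O)OO
Why: Shi asymmetric epoxidation (chiral dioxirane, spiro transition state) is the ring-forming step: C5=C6 is deactivated by the nitrile and no other olefin is present, so oxygen goes only to the E C3=C4 bond, and the D-fructose-derived catalyst delivers it to the face that gives the (3R,4R)-trans-oxirane, which is also the face anti to the CMe2–O arm of the neighbouring stereocentre (matched case).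

Step 7
Reactants: 7 (2E)-3-{(2R,3R)-3-[(3R)-2,2-dimethyl-5-oxooxolan-3-yl]oxiran-2-yl}but-2-enenitrile
Product: 8 (2E)-3-{(2R,3R)-3-[(3R)-5-hydroxy-2,2-dimethyloxolan-3-yl]oxiran-2-yl}but-2-enal
Conditions: i-Bu2AlH (3 equiv), CH2Cl2, −78 °C; EtOAc, then aq. potassium sodium tartrate (pH 7), wet silica
Reagents that add atoms: water, O
Why: Hydride reduction with i-Bu2AlH stops at −78 °C at the aluminium lactolate and at the N-aluminio aldimine, so neutral work-up gives lactol and enal in one operation without touching the oxirane or any stereocentre.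

Step 8
Reactants: 3 (R)-terebic acid
Product: 9 (4S)-4-(hydroxymethyl)-5,5-dimethyloxolan-2-one
Conditions: BH3·SMe2 (1.3 equiv), THF, 0 → 20 °C; MeOH quench, evaporation
Reagents that add atoms: none
Why: Borane reduction as in step 3 reduces the acid before the lactone and leaves the stereocentre alone.

Step 9
Reactants: 9 (4S)-4-(hydroxymethyl)-5,5-dimethyloxolan-2-one
Product: 10 (4S)-4-(hydroxymethyl)-5,5-dimethyloxolan-2-ol
Conditions: i-Bu2AlH (2.2 equiv), CH2Cl2/THF, −78 °C; aq. potassium sodium tartrate
Reagents that add atoms: none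
Why: Half-reduction of the γ-lactone with i-Bu2AlH (one equivalent is used up by the hydroxyl) gives the lactol, the ring–chain tautomer of the hydroxy aldehyde needed next, with the stereocentre untouched.

Step 10
Reactants: 10 (4S)-4-(hydroxymethyl)-5,5-dimethyloxolan-2-ol
Product: 11 (2S)-2-(2-hydroxypropan-2-yl)-5-methylhex-4-en-1-ol
Conditions: i-PrPPh3I (3.5 equiv), n-BuLi (3.4 equiv), THF, 0 → 20 °C
Reagents that add atoms: isopropyltriphenylphosphonium iodide, CC(C)[P+](c1ccccc1)(c1ccccc1)c1ccccc1.[I-]
Why: In this Wittig olefination of a lactol the non-stabilised isopropylidene ylide opens the lactol to the aldehyde and olefinates it to the prenyl olefin (no E/Z issue), freeing the tertiary hydroxyl.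

Step 11
Reactants: 11 (2S)-2-(2-hydroxypropan-2-yl)-5-methylhex-4-en-1-ol
Product: 12 (2S)-2-(2-hydroxypropan-2-yl)-5-methylhexane-1,5-diol
Conditions: Co(acac)2 (0.2 equiv), PhSiH3 (2.5 equiv), O2 (1 atm), i-PrOH/THF, 20 °C
Reagents that add atoms: dioxygen, O=O
Why: Mukaiyama hydration (cobalt-hydride hydrogen-atom transfer, then O2 capture) puts the hydroxyl on the tertiary carbon of the only olefin, tolerates free hydroxyls and leaves the remote stereocentre alone.

Step 12
Reactants: 12 (2S)-2-(2-hydroxypropan-2-yl)-5-methylhexane-1,5-diol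
Product: 13 (2R)-5-hydroxy-2-(2-hydroxypropan-2-yl)-5-methylhexanal
Conditions: SO3·pyridine, DMSO, i-Pr2NEt, CH2Cl2, 0 °C
Reagents that add atoms: none
Why: In the Parikh–Doering oxidation only the primary hydroxyl can be oxidised, and the mild amine base at 0 °C neither epimerises the α-centre nor causes retro-aldol cleavage (the product sits largely as its δ-lactol).

Step 13
Reactants: 13 (2R)-5-hydroxy-2-(2-hydroxypropan-2-yl)-5-methylhexanal
Product: 14 (3E,5S)-8-hydroxy-5-(2-hydroxypropan-2-yl)-8-methylnon-3-en-2-one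
Conditions: Ph3P=CHC(O)CH3 (1.3 equiv), toluene, 80 °C
Reagents that add atoms: 1-(triphenylphosphoranylidene)propan-2-one, CC(=O)C=P(c1ccccc1)(c1ccccc1)c1ccccc1
Why: The Wittig reaction with a stabilised ylide runs under neutral conditions on the open-chain tautomer and gives the E-enone without base-induced retro-aldol reaction or epimerisation.

Step 14
Reactants: 14 (3E,5S)-8-hydroxy-5-(2-hydroxypropan-2-yl)-8-methylnon-3-en-2-one
Product: 15 (4E,6S)-6-(2-hydroxypropan-2-yl)-3,9-dimethyldeca-1,4-diene-3,9-diol
Conditions: CH2=CHMgBr (4 equiv), THF, −78 → 0 °C; aq. NH4Cl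
Reagents that add atoms: vinylmagnesium bromide, C=C[Mg]Br
Why: Grignard 1,2-addition of the vinyl reagent to the methyl ketone (the vinyl-ionol tactic of carotenoid chemistry) gives the tertiary carbinol as a mixture at C-3, a centre that is destroyed in the next step.

Step 15
Reactants: 15 (4E,6S)-6-(2-hydroxypropan-2-yl)-3,9-dimethyldeca-1,4-diene-3,9-diol
Product: 16 [(2E,4E,6S)-9-hydroxy-6-(2-hydroxypropan-2-yl)-3,9-dimethyldeca-2,4-dien-1-yl]triphenylphosphonium bromide
Conditions: PPh3·HBr (1.05 equiv), MeOH, 20 °C; crystallised from EtOAc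
Reagents that add atoms: triphenylphosphine hydrobromide, [Br-].c1ccccc1[PH+](c1ccccc1)c1ccccc1
Why: Allylic transposition (SN1') of the bis-allylic tertiary carbinol: the pentadienyl cation is captured by PPh3 at the unhindered primary terminus, which gives the conjugated salt with the preferred E C5'=C6' bond and leaves C-2' untouched.

Step 16
Reactants: 16 right-end C15 phosphonium bromide; 17 crocetin dialdehyde
Product: 19 right-half C35 hydroxy polyenal, via C15 ylide 18 (not isolated)
Conditions: NaOMe (1.05 equiv), 17 (3 equiv), CH2Cl2/MeOH, 0 → 20 °C; then I2 (cat.), heptane/EtOAc, daylight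
Reagents that add atoms: none
Why: Wittig reaction of the semi-stabilised ylide with an excess of the symmetrical dialdehyde gives the mono-adduct (the surplus dialdehyde is recovered), and the new C7'=C8' bond is equilibrated to E with iodine.

Step 17
Reactants: 19 right-half C35 hydroxy polyenal
Product: 20 right-half C35 polyenol
Conditions: NaBH4, THF/MeOH, 0 °C
Reagents that add atoms: none
Why: Sodium borohydride 1,2-reduction converts the polyenal into the primary allylic alcohol without affecting any stereocentre.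

Step 18
Reactants: 20 right-half C35 polyenol
Product: 21 right-half C35 phosphonium bromide
Conditions: PPh3·HBr (1.05 equiv), CH2Cl2/MeOH, 20 °C
Reagents that add atoms: triphenylphosphine hydrobromide, [Br-].c1ccccc1[PH+](c1ccccc1)c1ccccc1
Why: Phosphonium salt formation from the polyenylic alcohol goes through the delocalised cation, which PPh3 captures at the primary terminus so that full conjugation is kept.

Step 19
Reactants: 21 right-half C35 phosphonium bromide; 8 epoxy enal lactol
Product: 23 lactol-ended 3,4-epoxy C47 polyene, via C35 ylide 22 (not isolated)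
Conditions: NaN(SiMe3)2 (1.0 equiv), THF, −78 °C; 8 (1.2 equiv), −78 → 0 °C; then heptane/EtOAc, 70 °C, dark; Et3N-washed silica
Reagents that add atoms: none
Why: In this Wittig reaction the salt-free polyenyl ylide, too weak a base to open the lactol or to enolise the epoxy enal at −78 °C, reacts with the free conjugated aldehyde and leaves the masked one alone; the new C7=C8 bond is brought to E by warming and the four stereocentres are not involved.

Step 20
Reactants: 23 lactol-ended 3,4-epoxy C47 polyene
Product: 24 CNP0268815.3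
Conditions: i-PrPPh3I (6 equiv), n-BuLi (5.8 equiv), THF, 0 °C; 23, 0 → 20 °C; pH 8 phosphate work-up; Et3N-washed silica, crystallisation of the all-E isomer
Reagents that add atoms: isopropyltriphenylphosphonium iodide, CC(C)[P+](c1ccccc1)(c1ccccc1)c1ccccc1.[I-]
Why: Wittig olefination of the γ-lactol with the non-stabilised isopropylidene ylide, as in step 10, creates the prenyl group and frees the C-1 hydroxyl in the last step under basic conditions, which the acid-labile allylic oxirane and the polyene tolerate, and no stereocentre is touched.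

## Compound list

1 | (±)-terebic acid (rac-2,2-dimethyl-5-oxooxolane-3-carboxylic acid) | O=C1CC(C(=O)O)C(C)(C)O1 | starting material
2 | (S)-terebic acid, (3S)-2,2-dimethyl-5-oxooxolane-3-carboxylic acid | O=C1C[C@H](C(=O)O)C(C)(C)O1 | intermediate
3 | (R)-terebic acid, (3R)-2,2-dimethyl-5-oxooxolane-3-carboxylic acid | O=C1C[C@@H](C(=O)O)C(C)(C)O1 | intermediate
4 | (4R)-4-(hydroxymethyl)-5,5-dimethyloxolan-2-one | O=C1C[C@H](CO)C(C)(C)O1 | intermediate
5 | (3S)-2,2-dimethyl-5-oxooxolane-3-carbaldehyde | O=C1C[C@H](C=O)C(C)(C)O1 | intermediate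
6 | (2E,4E)-5-[(3R)-2,2-dimethyl-5-oxooxolan-3-yl]-3-methylpenta-2,4-dienenitrile | O=C1C[C@H](/C=C/C(C)=C/C#N)C(C)(C)O1 | intermediate
7 | (2E)-3-{(2R,3R)-3-[(3R)-2,2-dimethyl-5-oxooxolan-3-yl]oxiran-2-yl}but-2-enenitrile | O=C1C[C@H]([C@H]2O[C@@H]2/C(C)=C/C#N)C(C)(C)O1 | intermediate
8 | (2E)-3-{(2R,3R)-3-[(3R)-5-hydroxy-2,2-dimethyloxolan-3-yl]oxiran-2-yl}but-2-enal (lactol, both anomers) | OC1C[C@H]([C@H]2O[C@@H]2/C(C)=C/C=O)C(C)(C)O1 | intermediate
9 | (4S)-4-(hydroxymethyl)-5,5-dimethyloxolan-2-one | O=C1C[C@@H](CO)C(C)(C)O1 | intermediate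
10 | (4S)-4-(hydroxymethyl)-5,5-dimethyloxolan-2-ol (lactol, both anomers, in equilibrium with its ring–chain tautomers) | OC1C[C@@H](CO)C(C)(C)O1 | intermediate
11 | (2S)-2-(2-hydroxypropan-2-yl)-5-methylhex-4-en-1-ol | OC[C@H](CC=C(C)C)C(C)(C)O | intermediate
12 | (2S)-2-(2-hydroxypropan-2-yl)-5-methylhexane-1,5-diol | OC[C@H](CCC(C)(C)O)C(C)(C)O | intermediate
13 | (2R)-5-hydroxy-2-(2-hydroxypropan-2-yl)-5-methylhexanal (drawn open; in equilibrium with its δ-lactol) | O=C[C@H](CCC(C)(C)O)C(C)(C)O | intermediate
14 | (3E,5S)-8-hydroxy-5-(2-hydroxypropan-2-yl)-8-methylnon-3-en-2-one | CC(=O)/C=C/[C@H](CCC(C)(C)O)C(C)(C)O | intermediate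
15 | (4E,6S)-6-(2-hydroxypropan-2-yl)-3,9-dimethyldeca-1,4-diene-3,9-diol (both C-3 epimers) | C=CC(C)(O)/C=C/[C@H](CCC(C)(C)O)C(C)(C)O | intermediate
16 | [(2E,4E,6S)-9-hydroxy-6-(2-hydroxypropan-2-yl)-3,9-dimethyldeca-2,4-dien-1-yl]triphenylphosphonium bromide | [Br-].c1ccccc1[P+](c1ccccc1)(c1ccccc1)C/C=C(C)/C=C/[C@H](CCC(C)(C)O)C(C)(C)O | intermediate
17 | crocetin dialdehyde, (2E,4E,6E,8E,10E,12E,14E)-2,6,11,15-tetramethylhexadeca-2,4,6,8,10,12,14-heptaenedial | O=C/C(C)=C/C=C/C(C)=C/C=C/C=C(C)/C=C/C=C(C)/C=O | starting material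
18 | ylide of 16 (carbanion at C-1 next to P; not isolated) | c1ccccc1[P+](c1ccccc1)(c1ccccc1)[CH-]/C=C(C)/C=C/[C@H](CCC(C)(C)O)C(C)(C)O | intermediate
19 | (22S)-all-E-25-hydroxy-22-(2-hydroxypropan-2-yl)-2,6,11,15,19,25-hexamethylhexacosa-2,4,6,8,10,12,14,16,18,20-decaenal (aldehyde carbon is C-8 of the carotenoid) | O=C/C(C)=C/C=C/C(C)=C/C=C/C=C(C)/C=C/C=C(C)/C=C/C=C(C)/C=C/[C@H](CCC(C)(C)O)C(C)(C)O | intermediate
20 | (22S)-all-E-22-(2-hydroxypropan-2-yl)-2,6,11,15,19,25-hexamethylhexacosa-2,4,6,8,10,12,14,16,18,20-decaene-1,25-diol | OC/C(C)=C/C=C/C(C)=C/C=C/C=C(C)/C=C/C=C(C)/C=C/C=C(C)/C=C/[C@H](CCC(C)(C)O)C(C)(C)O | intermediate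
21 | triphenylphosphonium bromide of 20 (PPh3 in place of the C-1 hydroxyl; all-E; 22S) | [Br-].c1ccccc1[P+](c1ccccc1)(c1ccccc1)C/C(C)=C/C=C/C(C)=C/C=C/C=C(C)/C=C/C=C(C)/C=C/C=C(C)/C=C/[C@H](CCC(C)(C)O)C(C)(C)O | intermediate
22 | ylide of 21 (carbanion at C-1 next to P; not isolated) | c1ccccc1[P+](c1ccccc1)(c1ccccc1)[CH-]/C(C)=C/C=C/C(C)=C/C=C/C=C(C)/C=C/C=C(C)/C=C/C=C(C)/C=C/[C@H](CCC(C)(C)O)C(C)(C)O | intermediate
23 | lactol-ended 3,4-epoxy C47 polyene: the target skeleton in which the prenyl group and the C-1 oxygen are still tied up as a (3R)-5-hydroxy-2,2-dimethyloxolan-3-yl ring; (2R,3R)-oxirane, all-E dodecaene, (2'S) dihydroxy end; both anomers | OC1C[C@H]([C@H]2O[C@@H]2/C(C)=C/C=C/C(C)=C/C=C/C(C)=C/C=C/C=C(C)/C=C/C=C(C)/C=C/C=C(C)/C=C/[C@H](CCC(C)(C)O)C(C)(C)O)C(C)(C)O1 | intermediate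
24 | CNP0268815.3, (2R,3R,4R,2'S)-3,4-epoxy-2'-(3-hydroxy-3-methylbutyl)-2-(3-methylbut-2-enyl)-3',4'-didehydro-1,2,3,4,1',2'-hexahydro-ψ,ψ-carotene-1,1'-diol, all-E | CC(C)=CC[C@H]([C@H]1O[C@@H]1/C(C)=C/C=C/C(C)=C/C=C/C(C)=C/C=C/C=C(C)/C=C/C=C(C)/C=C/C=C(C)/C=C/[C@H](CCC(C)(C)O)C(C)(C)O)C(C)(C)O | target

## Step count

Total step count: 20.
Longest linear sequence: 14 steps (step 2, then steps 8 to 20). The left-hand branch (steps 1 and 3 to 7) joins at step 19.

## Steps most likely to fail

**Step 19.** The union is run with a free lactol (a masked aliphatic aldehyde) beside the enal, and the γ,δ-epoxy enal is base-sensitive; the ylide may attack the ring-opened lactol or the epoxy enal may isomerise.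
The fallback unveils the prenyl group before the union and sets out from 7. One equivalent of i-Bu2AlH at −78 °C reduces only the lactone, giving (2E)-3-{(2R,3R)-3-[(3R)-5-hydroxy-2,2-dimethyloxolan-3-yl]oxiran-2-yl}but-2-enenitrile F1. The isopropylidene ylide of step 20 turns this lactol into (2E)-3-{(2R,3R)-3-[(3R)-2-hydroxy-2,6-dimethylhept-5-en-3-yl]oxiran-2-yl}but-2-enenitrile F2. A second i-Bu2AlH reduction of the nitrile gives (2E)-3-{(2R,3R)-3-[(3R)-2-hydroxy-2,6-dimethylhept-5-en-3-yl]oxiran-2-yl}but-2-enal F3, which has only one carbonyl group. Its Wittig reaction with ylide 22 forms the target directly, so the fallback comes back to the route at 24.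

**Step 6.** The lactone may be saponified at pH 10, or the oxygen transfer may be slow or poorly selective on the olefin next to the branched ring carbon.
The fallback builds the oxirane by carbon–carbon bond formation instead of oxygen transfer and sets out from 5. The salt 1-[(2E)-3-cyano-2-methylprop-2-en-1-yl]thiolan-1-ium bromide F4 (from thiolane and 4-bromo-3-methylbut-2-enenitrile) is deprotonated with KOt-Bu in THF at −78 °C to [(2E)-3-cyano-2-methylprop-2-en-1-ylide]thiolanium F5. This adds to aldehyde 5 in a Corey–Chaykovsky epoxidation: Felkin–Anh attack anti to the CMe2–O arm sets C-3 as R, and closure of the anti betaine gives the trans-oxirane. The product is 7, where the fallback comes back to the route (steps 5 and 6 are replaced).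

**Step 15.** The pentadienyl cation formed with PPh3·HBr can be trapped by the neighbouring tertiary hydroxyls (cyclic ethers), and the E/Z ratio at C5'=C6' may be poor.
The fallback avoids the cation and sets out from 13. A Horner–Wadsworth–Emmons reaction with triethyl 3-methyl-4-phosphonocrotonate (LiN(SiMe3)2, THF, −78 °C) gives ethyl (2E,4E,6S)-9-hydroxy-6-(2-hydroxypropan-2-yl)-3,9-dimethyldeca-2,4-dienoate F6. Reduction with i-Bu2AlH gives (2E,4E,6S)-6-(2-hydroxypropan-2-yl)-3,9-dimethyldeca-2,4-diene-1,9-diol F7. The primary allylic hydroxyl alone is exchanged with CBr4/PPh3 to give (2E,4E,6S)-1-bromo-6-(2-hydroxypropan-2-yl)-3,9-dimethyldeca-2,4-dien-9-ol F8, and SN2 displacement with PPh3 in toluene gives the salt 16, where the fallback comes back to the route.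

## Further compounds

F1 | step 19 | (2E)-3-{(2R,3R)-3-[(3R)-5-hydroxy-2,2-dimethyloxolan-3-yl]oxiran-2-yl}but-2-enenitrile | OC1C[C@H]([C@H]2O[C@@H]2/C(C)=C/C#N)C(C)(C)O1
F2 | step 19 | (2E)-3-{(2R,3R)-3-[(3R)-2-hydroxy-2,6-dimethylhept-5-en-3-yl]oxiran-2-yl}but-2-enenitrile | CC(C)=CC[C@H]([C@H]1O[C@@H]1/C(C)=C/C#N)C(C)(C)O
F3 | step 19 | (2E)-3-{(2R,3R)-3-[(3R)-2-hydroxy-2,6-dimethylhept-5-en-3-yl]oxiran-2-yl}but-2-enal | CC(C)=CC[C@H]([C@H]1O[C@@H]1/C(C)=C/C=O)C(C)(C)O
F4 | step 6 | 1-[(2E)-3-cyano-2-methylprop-2-en-1-yl]thiolan-1-ium bromide | N#C/C=C(C)/C[S+]1CCCC1.[Br-]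
F5 | step 6 | [(2E)-3-cyano-2-methylprop-2-en-1-ylide]thiolanium (sulfonium ylide, made in the flask) | N#C/C=C(C)/[CH-][S+]1CCCC1
F6 | step 15 | ethyl (2E,4E,6S)-9-hydroxy-6-(2-hydroxypropan-2-yl)-3,9-dimethyldeca-2,4-dienoate | CCOC(=O)/C=C(C)/C=C/[C@H](CCC(C)(C)O)C(C)(C)O
F7 | step 15 | (2E,4E,6S)-6-(2-hydroxypropan-2-yl)-3,9-dimethyldeca-2,4-diene-1,9-diol | OC/C=C(C)/C=C/[C@H](CCC(C)(C)O)C(C)(C)O
F8 | step 15 | (2E,4E,6S)-1-bromo-6-(2-hydroxypropan-2-yl)-3,9-dimethyldeca-2,4-dien-9-ol | BrC/C=C(C)/C=C/[C@H](CCC(C)(C)O)C(C)(C)O
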